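**Assumption (one line):** the target SMILES has no stereocentre and no stereogenic double bond, and the 18-membered ring is taken as conformationally mobile, so the compound is achiral and no enantioselective step is needed.

Ring labels: A = ring with the free OH para to its ether O; B = catechol-type ring (OH ortho to its ether O); C = para-phenylene; D = meta-phenylene.

## Retrosynthetic overview

1. Target ⇐ O-demethylation (ring B) and Baeyer–Villiger/Dakin oxidation of a ring-A CHO, which earlier serves as the SNAr activator.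
2. Key disconnection: ring D and the 18-membered macrocycle are opened together, by a retro pyrone Diels–Alder / CO2 loss / PhSO2H elimination, to a 3-aryloxy-2-pyrone tethered to an (E)-vinyl sulfone (11).
3. 11 ⇐ B-alkyl Suzuki coupling (ring A–CH2CH2–ring B bridge) of styrene 6 with aryl bromide 9.
4. 6 ⇐ Ullmann diaryl ether (B–O–C), Wittig methylenation, one-pot DIBAL/HWE; 9 ⇐ SNAr of 3-hydroxy-2-pyrone on 3-bromo-4-fluorobenzaldehyde.
5. Ring order: A, B and C are bought; ring D and the macrocycle (with a transient bicyclic lactone) form last, in one operation.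

## Route

Step 1
Reactants: 1 methyl 3-(4-hydroxyphenyl)propanoate; 2 3-bromo-4-methoxybenzaldehyde
Product: 3 methyl 3-[4-(5-formyl-2-methoxyphenoxy)phenyl]propanoate
Conditions: CuI (10 mol %), N,N-dimethylglycine·HCl (30 mol %), Cs2CO3, dioxane, 100 °C
Reagents that add atoms: none
Why: Ullmann-type Cu(I)/amino-acid diaryl ether coupling of the only phenol with the aryl bromide; aldehyde and methyl ester tolerate anhydrous carbonate, and no stereocentre is formed.

Step 2
Reactants: 3 methyl 3-[4-(5-formyl-2-methoxyphenoxy)phenyl]propanoate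
Product: 4 methyl 3-[4-(5-ethenyl-2-methoxyphenoxy)phenyl]propanoate
Conditions: Ph3PCH3Br, NaHMDS, THF, 0 °C → rt
Reagents that add atoms: methyltriphenylphosphonium bromide, C[P+](c1ccccc1)(c1ccccc1)c1ccccc1.[Br-]
Why: Wittig methylenation; the non-stabilised ylide reacts with the aldehyde far faster than with the methyl ester at 0 °C.

Step 3
Reactants: 4 methyl 3-[4-(5-ethenyl-2-methoxyphenoxy)phenyl]propanoate
Product: 6 4-ethenyl-1-methoxy-2-{4-[(3E)-4-(phenylsulfonyl)but-3-en-1-yl]phenoxy}benzene, via aldehyde 5 (not isolated)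
Conditions: DIBAL-H (1.05 equiv), CH2Cl2, −78 °C; then LiCH(SO2Ph)P(O)(OEt)2 (from the phosphonate + n-BuLi, THF), −78 °C → rt
Reagents that add atoms: diethyl [(phenylsulfonyl)methyl]phosphonate, CCOP(=O)(CS(=O)(=O)c1ccccc1)OCC
Why: One-pot DIBAL half-reduction / Horner–Wadsworth–Emmons olefination; the aluminium hemiacetal releases aldehyde 5 as the sulfonyl-stabilised phosphonate anion consumes it, the stabilised anion gives the (E)-vinyl sulfone, and the styrene is inert.

Step 4
Reactants: 7 3-hydroxy-2H-pyran-2-one; 8 3-bromo-4-fluorobenzaldehyde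
Product: 9 3-bromo-4-[(2-oxo-2H-pyran-3-yl)oxy]benzaldehyde
Conditions: K2CO3, DMF, 70 °C
Reagents that add atoms: none
Why: SNAr: the phenol-like enolic oxygen of the hydroxypyrone displaces fluoride para to CHO via a Meisenheimer complex, while the bromide meta to CHO is not activated and stays.

Step 5
Reactants: 6 4-ethenyl-1-methoxy-2-{4-[(3E)-4-(phenylsulfonyl)but-3-en-1-yl]phenoxy}benzene; 9 3-bromo-4-[(2-oxo-2H-pyran-3-yl)oxy]benzaldehyde
Product: 11 3-[2-(4-methoxy-3-{4-[(3E)-4-(phenylsulfonyl)but-3-en-1-yl]phenoxy}phenyl)ethyl]-4-[(2-oxo-2H-pyran-3-yl)oxy]benzaldehyde, via alkyl-9-BBN borane 10 (not isolated)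
Conditions: 9-BBN (1.05 equiv), THF, 0 °C → rt; then 9, Pd(dppf)Cl2 (5 mol %), AsPh3, Cs2CO3, DMF/H2O, 40 °C
Reagents that add atoms: none
Why: Anti-Markovnikov hydroboration of the terminal styrene (the 1,2-disubstituted, electron-poor vinyl sulfone reacts far more slowly with 9-BBN), then B-alkyl Suzuki–Miyaura coupling with the aryl bromide under mild carbonate conditions that spare pyrone, aldehyde and vinyl sulfone.

Step 6
Reactants: 11 3-[2-(4-methoxy-3-{4-[(3E)-4-(phenylsulfonyl)but-3-en-1-yl]phenoxy}phenyl)ethyl]-4-[(2-oxo-2H-pyran-3-yl)oxy]benzaldehyde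
Product: 14 macrocyclic aldehyde (dihydroptychantol A skeleton; CHO in place of the ring-A OH; OMe on ring B), via bicyclic lactone 12 (not isolated), via sulfonylcyclohexadiene 13 (not isolated)
Conditions: o-dichlorobenzene (1 mM), BHT (cat.), 180 °C, sealed tube, 16 h
Reagents that add atoms: none
Why: Intramolecular pyrone Diels–Alder / retro-Diels–Alder (−CO2) / elimination of benzenesulfinic acid, a cascade of the type known to close bis(bibenzyl) cyclophanes; the sulfone-bearing carbon bonds to the oxygenated pyrone C3 ("ortho" rule for a 1-donor diene), which places the CH2CH2 tether meta to the aryloxy group, so ring D and the 18-membered ring close together, and the sp3 centres of 12 and 13 are erased on aromatisation.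

Step 7
Reactants: 14 macrocyclic aldehyde
Product: 16 ring-B mono-O-methyl ether of dihydroptychantol A, via aryl formate 15 (not isolated)
Conditions: mCPBA, CH2Cl2, rt; then K2CO3 (cat.), MeOH, rt
Reagents that add atoms: mCPBA, OOC(=O)c1cccc(Cl)c1
Why: Baeyer–Villiger (Dakin-type) oxidation; the electron-rich p-aryloxyphenyl group migrates in the Criegee intermediate to give the aryl formate, which is methanolysed in the same flask.

Step 8
Reactants: 16 ring-B mono-O-methyl ether of dihydroptychantol A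
Product: 17 dihydroptychantol A
Conditions: BBr3, CH2Cl2, −78 °C → rt; then MeOH/H2O
Reagents that add atoms: none
Why: Lewis-acid aryl methyl ether cleavage (bromide SN2 on the O-methyl of the ArO(Me)–BBr3 adduct); the diaryl ethers are untouched and the achiral target is released.

## Compound list

1 | methyl 3-(4-hydroxyphenyl)propanoate | COC(=O)CCc1ccc(O)cc1 | starting material
2 | 3-bromo-4-methoxybenzaldehyde | COc1ccc(C=O)cc1Br | starting material
3 | methyl 3-[4-(5-formyl-2-methoxyphenoxy)phenyl]propanoate | COC(=O)CCc1ccc(Oc2cc(C=O)ccc2OC)cc1 | intermediate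
4 | methyl 3-[4-(5-ethenyl-2-methoxyphenoxy)phenyl]propanoate | COC(=O)CCc1ccc(Oc2cc(C=C)ccc2OC)cc1 | intermediate
5 | 3-[4-(5-ethenyl-2-methoxyphenoxy)phenyl]propanal (not isolated) | O=CCCc1ccc(Oc2cc(C=C)ccc2OC)cc1 | intermediate
6 | 4-ethenyl-1-methoxy-2-{4-[(3E)-4-(phenylsulfonyl)but-3-en-1-yl]phenoxy}benzene | C=Cc1ccc(OC)c(Oc2ccc(CC/C=C/S(=O)(=O)c3ccccc3)cc2)c1 | intermediate
7 | 3-hydroxy-2H-pyran-2-one (commercial; the one-step pyrolysis product of mucic acid) | O=C1OC=CC=C1O | starting material
8 | 3-bromo-4-fluorobenzaldehyde | O=Cc1ccc(F)c(Br)c1 | starting material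
9 | 3-bromo-4-[(2-oxo-2H-pyran-3-yl)oxy]benzaldehyde | O=Cc1ccc(OC2=CC=COC2=O)c(Br)c1 | intermediate
10 | 9-[2-(4-methoxy-3-{4-[(3E)-4-(phenylsulfonyl)but-3-en-1-yl]phenoxy}phenyl)ethyl]-9-borabicyclo[3.3.1]nonane (not isolated) | COc1ccc(CCB2C3CCCC2CCC3)cc1Oc1ccc(CC/C=C/S(=O)(=O)c2ccccc2)cc1 | intermediate
11 | 3-[2-(4-methoxy-3-{4-[(3E)-4-(phenylsulfonyl)but-3-en-1-yl]phenoxy}phenyl)ethyl]-4-[(2-oxo-2H-pyran-3-yl)oxy]benzaldehyde | O=Cc1ccc(OC2=CC=COC2=O)c(CCc2ccc(OC)c(Oc3ccc(CC/C=C/S(=O)(=O)c4ccccc4)cc3)c2)c1 | intermediate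
12 | macrocyclic 2-oxabicyclo[2.2.2]oct-5-en-3-one cycloadduct (racemic endo/exo mixture, so no descriptors; all four sp3 centres are lost downstream; not isolated) | O=Cc1ccc2c(c1)CCc1ccc(OC)c(c1)Oc1ccc(cc1)CCC1C(S(=O)(=O)c3ccccc3)C3(O2)C=CC1OC3=O | intermediate
13 | macrocyclic trans-5-alkyl-6-(phenylsulfonyl)-1-aryloxycyclohexa-1,3-diene (racemic; one enantiomer written; not isolated) | O=Cc1ccc2c(c1)CCc1ccc(OC)c(c1)Oc1ccc(cc1)CC[C@H]1C=CC=C(O2)[C@@H]1S(=O)(=O)c1ccccc1 | intermediate
14 | macrocyclic aldehyde (dihydroptychantol A skeleton; CHO in place of the ring-A OH; OMe on ring B) | O=Cc1ccc2c(c1)CCc1ccc(OC)c(c1)Oc1ccc(cc1)CCc1cccc(c1)O2 | intermediate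
15 | macrocyclic aryl formate (OCHO on ring A; OMe on ring B; not isolated) | O=COc1ccc2c(c1)CCc1ccc(OC)c(c1)Oc1ccc(cc1)CCc1cccc(c1)O2 | intermediate
16 | ring-B mono-O-methyl ether of dihydroptychantol A | Oc1ccc2c(c1)CCc1ccc(OC)c(c1)Oc1ccc(cc1)CCc1cccc(c1)O2 | intermediate
17 | dihydroptychantol A | Oc1ccc2c(c1)CCc1ccc(O)c(c1)Oc1ccc(cc1)CCc1cccc(c1)O2 | target

## Step count and risk

Total step count: 8. Longest linear sequence: 7 (steps 1, 2, 3, 5, 6, 7, 8); step 4 is a one-step branch.

Three steps most likely to fail: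

1. **Step 6** (oligomerisation, sluggish or wrong-way cycloaddition in the 18-membered transition state). The fallback sets out from 6 and 9 and comes back at 14. Pyrone 9 and vinyl sulfone 6 are heated together at high concentration (toluene, 1 M, 150 °C), so the same cycloaddition/CO2 loss/sulfinate elimination builds ring D intermolecularly. It passes through the bicyclic lactone adduct F1 and the trans-sulfonylcyclohexadiene F2, neither isolated, and gives the open-chain 3-bromo-4-{3-[2-(4-(5-ethenyl-2-methoxyphenoxy)phenyl)ethyl]phenoxy}benzaldehyde F3. The macrocycle is then closed through the A–B bridge by a high-dilution intramolecular Heck reaction (Pd(OAc)2, P(o-tol)3, Et3N, DMF, 100 °C) to the macrocyclic (E)-stilbene aldehyde F4. Its C=C is hydrogenated (H2 1 atm, 5 % Pd/C, EtOAc, rt, stopped after one equivalent) to give 14.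

2. **Step 4** (the hydroxypyrone anion is a weak, ambident and base-sensitive nucleophile). The fallback sets out from 8 and comes back at 9, with the polarity of the C–O bond formation reversed. The activated fluoride of 8 is hydrolysed (KOH, DMSO/H2O, 70 °C) to 3-bromo-4-hydroxybenzaldehyde F5, which is also an inexpensive catalogue compound. This phenol is joined to commercial 3-bromo-2H-pyran-2-one by a copper-catalysed vinylic Ullmann etherification (CuI, N,N-dimethylglycine, Cs2CO3, dioxane, 60 °C). The α-bromo-enoate C–Br reacts much faster than the electron-rich aryl bromide ortho to the phenoxide, and the product is 9.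

3. **Step 5** (9-BBN touching the vinyl sulfone, or aqueous base damaging vinyl sulfone or pyrone). The fallback sets out from 6 and comes back at 11, replacing the in-situ borane by an isolable boron nucleophile made without a stoichiometric hydride. Iridium-catalysed hydroboration of the styrene with pinacolborane ([Ir(cod)Cl]2, dppe, CH2Cl2, rt) gives the linear pinacol boronate F6. KHF2 in aqueous MeOH converts it into the crystalline potassium trifluoroborate F7. F7 is coupled with 9 under alkyltrifluoroborate cross-coupling conditions (Pd(OAc)2, RuPhos, K2CO3, toluene/H2O, 80 °C) to give 11.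

## Further compounds

F1 | step 6 | bicyclic lactone adduct of 9 with 6 (racemic endo/exo mixture, not isolated) | O=Cc1ccc(OC23C=CC(OC2=O)C(CCc2ccc(Oc4cc(C=C)ccc4OC)cc2)C3S(=O)(=O)c2ccccc2)c(Br)c1
F2 | step 6 | trans-sulfonylcyclohexadiene from F1 after CO2 loss (racemic; one enantiomer written; not isolated) | O=Cc1ccc(OC2=CC=C[C@H](CCc3ccc(Oc4cc(C=C)ccc4OC)cc3)[C@H]2S(=O)(=O)c2ccccc2)c(Br)c1
F3 | step 6 | 3-bromo-4-{3-[2-(4-(5-ethenyl-2-methoxyphenoxy)phenyl)ethyl]phenoxy}benzaldehyde | O=Cc1ccc(Oc2cccc(CCc3ccc(Oc4cc(C=C)ccc4OC)cc3)c2)c(Br)c1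
F4 | step 6 | macrocyclic (E)-stilbene aldehyde (14 with CH=CH in place of the ring A–ring B CH2CH2) | O=Cc1ccc2c(c1)/C=C/c1ccc(OC)c(c1)Oc1ccc(cc1)CCc1cccc(c1)O2
F5 | step 4 | 3-bromo-4-hydroxybenzaldehyde | O=Cc1ccc(O)c(Br)c1
F6 | step 5 | 2-[2-(4-methoxy-3-{4-[(3E)-4-(phenylsulfonyl)but-3-en-1-yl]phenoxy}phenyl)ethyl]-4,4,5,5-tetramethyl-1,3,2-dioxaborolane | COc1ccc(CCB2OC(C)(C)C(C)(C)O2)cc1Oc1ccc(CC/C=C/S(=O)(=O)c2ccccc2)cc1
F7 | step 5 | potassium trifluoro[2-(4-methoxy-3-{4-[(3E)-4-(phenylsulfonyl)but-3-en-1-yl]phenoxy}phenyl)ethyl]borate | COc1ccc(CC[B-](F)(F)F)cc1Oc1ccc(CC/C=C/S(=O)(=O)c2ccccc2)cc1.[K+]
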